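## Retrosynthetic overview

1. Eudesmane numbering is used: ring A = C1–C5 + C10, ring B = C5–C10, C14 = methyl on C10, C15 = methyl on C4, C11–C13 = side chain on C7. β is the face that carries C14, and the substituents on C3, C7, C8 and C10 are all β.
2. The strategy rests on one feature. C14 on C10 and the oxygen on C8 share the β face of ring B, and C10 is bonded to C5 of the ring A alkene C4=C5. C14 can therefore enter as the CH2 of a C5–C10–C14 cyclopropane handed over from the C8 hydroxyl, and the enol of a C3 ketone later cuts the surplus C5–C14 bond.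
3. Late disconnections are the C3 ester, the C8 acetate and C12 methyl ester (opening of the cis 8β,12-olide), C13 (Mannich methylenation), C7–C11 (alkylation of a C8 ketone) and C15 (thiomethylation and desulfurisation at C4).
4. Rings A and B come intact from 6-methoxy-2-tetralone. The three-membered ring is closed in step 4 and opened in step 5. A temporary γ-lactone is closed in step 12 and opened in step 15.

Key step: step 4

Remark: the two CH2 flanks of a 2-tetralone are too alike for reliable chemical asymmetric hydride transfer, so C8 is set enzymatically. A commercial ketoreductase panel is assumed to contain an (S)-selective enzyme for 1.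

## Route

Step 1
Reactants: 1 6-methoxy-2-tetralone
Product: 2 (S)-6-methoxy-1,2,3,4-tetrahydronaphthalen-2-ol
Conditions: (S)-selective ketoreductase, NADP+ (cat.), i-PrOH, phosphate buffer pH 7, 30 °C
Reagents that add atoms: none
Why: Enzymatic ketone reduction with isopropanol-driven cofactor recycling, in which the binding pocket tells the benzylic flank from the CH2CH2 flank and hydride reaches one carbonyl face only, setting C8 as S (oxygen β).

Step 2
Reactants: 2 (S)-6-methoxy-1,2,3,4-tetrahydronaphthalen-2-ol
Product: 3 (S)-6-methoxy-1,2,3,4,5,8-hexahydronaphthalen-2-ol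
Conditions: Li, NH3(l), THF, t-BuOH, −78 to −33 °C; NH4Cl
Reagents that add atoms: none
Why: Birch reduction of an anisole leaves the donor-substituted positions unsaturated, giving the C2=C3 enol ether and the tetrasubstituted C5=C10 alkene, while the C8 alkoxide is a spectator.

Step 3
Reactants: 3 (S)-6-methoxy-1,2,3,4,5,8-hexahydronaphthalen-2-ol; 4 ethylene glycol
Product: 5 octal-5(10)-en-8β-ol 3-ethylene ketal
Conditions: HOCH2CH2OH (10 equiv), pyridinium tosylate (cat.), CH2Cl2, rt
Reagents that add atoms: ethylene glycol OCCO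
Why: Acid-catalysed ketal exchange, in which protonation of the enol ether at C2 gives the C3 oxocarbenium ion that the diol traps with loss of methanol, and since no free ketone appears under the weak acid the alkene stays at C5=C10.

Step 4
Reactants: 5 octal-5(10)-en-8β-ol 3-ethylene ketal; 6 diiodomethane
Product: 8 5β,10β-methanodecalin-8β-ol 3-ethylene ketal, via ethylzinc alkoxide 7 (not isolated)
Conditions: Et2Zn (4 equiv), CH2I2 (4 equiv), CH2Cl2, −15 °C to rt; aq. NH4Cl
Reagents that add atoms: diiodomethane ICI; diethylzinc CC[Zn]CC (ethylzinc unit of 7 only, lost on work-up)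
Why: Et2Zn first deprotonates the C8 hydroxyl to the ethylzinc alkoxide 7, the carbenoid EtZnCH2I (Furukawa variant of the Simmons–Smith reaction) docks on that oxygen, and CH2 passes to C5=C10 through the concerted butterfly transition state, so C10–C14 and C5–C14 form together. The closest known reaction type is the hydroxyl-directed cyclopropanation of cyclohex-3-enols and of 5(10)-unsaturated 19-nor steroid alcohols. The three-membered ring C5–C10–C14 closes in one [2+1] methylene transfer, which turns the octalin into a [4.4.1]propellane. Both new quaternary centres, C5 and C10, are fixed by the (S)-C8 carbinol, because in the ring B half-chair with a pseudoaxial O–Zn bond the bound carbenoid reaches only the alkene face syn to oxygen, the β face. Face selectivity is the only selectivity needed, since there is a single alkene, the dioxolane offers one oxygen to each face and so exerts no net bias, and the covalent Zn–O bond at C8 outweighs dative binding to the ketal. The electron-rich tetrasubstituted alkene suits the electrophilic carbenoid, and excess Et2Zn keeps the medium free of acid that would harm the ketal.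

Step 5
Reactants: 8 5β,10β-methanodecalin-8β-ol 3-ethylene ketal
Product: 10 (4aR,6S)-6-hydroxy-4a-methyl-4,4a,5,6,7,8-hexahydronaphthalen-2(3H)-one, via cyclopropyl ketone 9 (not isolated)
Conditions: 3 M aq. HCl, MeOH, 60 °C
Reagents that add atoms: water O
Why: Ketal hydrolysis gives 9, whose enol toward C4 is a vinylcyclopropane that is protonated at the least substituted carbon C14 with cleavage of C5–C14 (the protonolysis known for 5,10-methano-3-keto 19-nor steroids), so C14 becomes the β methyl on an untouched C10 and the C4=C5 enone appears, whereas cleavage of C5–C10 would put a bridgehead alkene into a bicyclo[4.4.1] frame.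

Step 6
Reactants: 10 (4aR,6S)-6-hydroxy-4a-methyl-4,4a,5,6,7,8-hexahydronaphthalen-2(3H)-one
Product: 11 8β-hydroxy-10β-methyl-4-(phenylthiomethyl)octal-4-en-3-one
Conditions: PhSH, 37% aq. HCHO, Et3N, EtOH, reflux
Reagents that add atoms: formaldehyde C=O; thiophenol Sc1ccccc1
Why: Kirk–Petrow thiomethylation, in which the extended dienol attacks formaldehyde at C4, water is lost and thiophenol adds to the exocyclic methylene, stopping cleanly at monoalkylation on this class of bicyclic enones.

Step 7
Reactants: 11 8β-hydroxy-10β-methyl-4-(phenylthiomethyl)octal-4-en-3-one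
Product: 12 8β-hydroxy-4,10β-dimethyloctal-4-en-3-one
Conditions: Raney Ni (deactivated by boiling in acetone), acetone–EtOH, rt to 40 °C
Reagents that add atoms: none
Why: Raney nickel desulfurisation cleaves both C–S bonds and leaves C15 as a methyl group, and the deactivated metal does not hydrogenate the now tetrasubstituted enone alkene.

Step 8
Reactants: 12 8β-hydroxy-4,10β-dimethyloctal-4-en-3-one
Product: 13 4,10β-dimethyloctal-4-ene-3β,8β-diol
Conditions: NaBH4, CeCl3·7H2O, MeOH, −20 °C
Reagents that add atoms: none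
Why: Luche 1,2-reduction, in which the small hydride attacks the ring A half-chair axially from the α face as in 4-en-3-one steroids, setting C3 as the pseudoequatorial 3β alcohol.

Step 9
Reactants: 13 4,10β-dimethyloctal-4-ene-3β,8β-diol
Product: 14 3β-(tert-butyldimethylsilyloxy)-4,10β-dimethyloctal-4-en-8β-ol
Conditions: TBSCl (1.05 equiv), imidazole, CH2Cl2, 0 °C
Reagents that add atoms: tert-butyldimethylsilyl chloride CC(C)(C)[Si](C)(C)Cl
Why: Site-selective silylation, since the pseudoequatorial C3 hydroxyl is open while the C8 hydroxyl is axial on the ring B chair and syn-diaxial to C14.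

Step 10
Reactants: 14 3β-(tert-butyldimethylsilyloxy)-4,10β-dimethyloctal-4-en-8β-ol
Product: 15 3β-(tert-butyldimethylsilyloxy)-4,10β-dimethyloctal-4-en-8-one
Conditions: Dess–Martin periodinane, CH2Cl2, rt
Reagents that add atoms: none
Why: Dess–Martin oxidation of the strained axial alcohol is fast and mild, spares the silyl ether and the alkene, and gives up the C8 centre only after its stereochemical information has been stored at C10.

Step 11
Reactants: 15 3β-(tert-butyldimethylsilyloxy)-4,10β-dimethyloctal-4-en-8-one; 16 methyl bromoacetate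
Product: 19 methyl 3β-(tert-butyldimethylsilyloxy)-8-oxo-13-noreudesm-4-en-12-oate (7β side chain), via lithium enolate 17 (not isolated), via C7 epimer mixture 18 (not isolated)
Conditions: LiN(i-Pr)2 (1.05 equiv), THF, −78 °C; 16 (1.05 equiv), DMPU, −78 to −20 °C; then MeOH, NaOMe (0.3 equiv), rt
Reagents that add atoms: methyl bromoacetate COC(=O)CBr; lithium diisopropylamide CC(C)[N-]C(C)C.[Li+] (Li of 17 only)
Why: Kinetic enolate alkylation, in which deprotonation goes to C7 because C9 is flanked by quaternary C10, SN2 attack on the bromoacetate forms C7–C11, and methoxide equilibration moves the side chain into the equatorial 7β position of the ring B chair locked by axial C14.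

Step 12
Reactants: 19 methyl 3β-(tert-butyldimethylsilyloxy)-8-oxo-13-noreudesm-4-en-12-oate (7β side chain)
Product: 21 3β-(tert-butyldimethylsilyloxy)-13-noreudesm-4-en-8β,12-olide (cis-fused), via lithium 8β-alkoxide 20 (not isolated)
Conditions: LiBH(s-Bu)3, THF, −78 to 0 °C; aq. NH4Cl
Reagents that add atoms: lithium tri-sec-butylborohydride [Li+].CCC(C)[BH-](C(C)CC)C(C)CC (Li of 20 only)
Why: Bulky-hydride reduction, in which the axial β trajectory at C8 is blocked by C14 (as in 3,3,5-trimethylcyclohexanone), so hydride enters from the α face and the axial 8β alkoxide 20 closes on the neighbouring equatorial ester to the cis γ-lactone.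

Step 13
Reactants: 21 3β-(tert-butyldimethylsilyloxy)-13-noreudesm-4-en-8β,12-olide (cis-fused)
Product: 23 13-(dimethylamino)-3β-(tert-butyldimethylsilyloxy)eudesm-4-en-8β,12-olide (C11 epimers), via lactone lithium enolate 22 (not isolated)
Conditions: LiN(i-Pr)2, THF, −78 °C; CH2=NMe2+ I−, −78 °C to rt
Reagents that add atoms: N,N-dimethylmethyleneiminium iodide C=[N+](C)C.[I-]; lithium diisopropylamide CC(C)[N-]C(C)C.[Li+] (Li of 22 only)
Why: Mannich reaction of the lactone enolate with Eschenmoser's salt forms C11–C13, and the configuration at C11 does not matter because that centre becomes sp2 in the next step.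

Step 14
Reactants: 23 13-(dimethylamino)-3β-(tert-butyldimethylsilyloxy)eudesm-4-en-8β,12-olide (C11 epimers)
Product: 25 3β-(tert-butyldimethylsilyloxy)eudesma-4,11(13)-dien-8β,12-olide, via trimethylammonium iodide 24 (not isolated)
Conditions: MeI, THF, rt; then sat. aq. NaHCO3, rt
Reagents that add atoms: iodomethane CI (present in 24 only)
Why: Quaternisation followed by E1cB (Hofmann-type) loss of trimethylamine is the standard unveiling of an α-methylene lactone and needs only bicarbonate.

Step 15
Reactants: 25 3β-(tert-butyldimethylsilyloxy)eudesma-4,11(13)-dien-8β,12-olide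
Product: 27 methyl 8β-hydroxy-3β-(tert-butyldimethylsilyloxy)eudesma-4,11(13)-dien-12-oate, via potassium carboxylate 26 (not isolated)
Conditions: KOH (1.1 equiv), THF–H2O, rt; evaporate; MeI, DMF, 0 °C to rt
Reagents that add atoms: potassium hydroxide [K+].[OH-]; iodomethane CI
Why: Saponification then carboxylate O-alkylation, which works because acyl–oxygen cleavage keeps the C8–O bond and its configuration, the hydroxy acids of cis 8β,12-eudesmanolides are isolable, the acrylate salt is a poor Michael acceptor, and esterification with MeI avoids the acid that would reclose the lactone.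

Step 16
Reactants: 27 methyl 8β-hydroxy-3β-(tert-butyldimethylsilyloxy)eudesma-4,11(13)-dien-12-oate
Product: 28 methyl 8β-acetoxy-3β-(tert-butyldimethylsilyloxy)eudesma-4,11(13)-dien-12-oate
Conditions: Ac2O, DMAP (cat.), pyridine, rt
Reagents that add atoms: acetic anhydride CC(=O)OC(C)=O
Why: DMAP-catalysed acylation is strong enough for the hindered axial C8 hydroxyl and removes the nucleophile that could reclose the lactone.

Step 17
Reactants: 28 methyl 8β-acetoxy-3β-(tert-butyldimethylsilyloxy)eudesma-4,11(13)-dien-12-oate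
Product: 29 methyl 8β-acetoxy-3β-hydroxyeudesma-4,11(13)-dien-12-oate
Conditions: Bu4NF, AcOH (1:1), THF, rt
Reagents that add atoms: none
Why: Buffered fluoride desilylation is neither acidic enough to ionise the C3 allylic alcohol nor basic enough to touch the acetate or the acrylate.

Step 18
Reactants: 29 methyl 8β-acetoxy-3β-hydroxyeudesma-4,11(13)-dien-12-oate; 30 (E)-3-methylpent-2-enoic acid
Product: 31 methyl 8β-acetoxy-3β-[(E)-3-methylpent-2-enoyloxy]eudesma-4,11(13)-dien-12-oate (3S,7R,8R,10R), the target
Conditions: DCC, DMAP (cat.), CH2Cl2, 0 °C to rt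
Reagents that add atoms: (E)-3-methylpent-2-enoic acid CC/C(C)=C/C(=O)O
Why: Steglich esterification acylates oxygen with retention at C3, and the low temperature, catalytic DMAP and absence of a stoichiometric amine base suppress γ-deprotonation, so the E alkene should be kept.

## Compound list

1 | 6-methoxy-2-tetralone | COc1ccc2c(c1)CCC(=O)C2 | starting material
2 | (S)-6-methoxy-1,2,3,4-tetrahydronaphthalen-2-ol | O[C@H]1CCc2cc(OC)ccc2C1 | intermediate
3 | (S)-6-methoxy-1,2,3,4,5,8-hexahydronaphthalen-2-ol | O[C@H]1CCC2=C(C1)CC=C(OC)C2 | intermediate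
4 | ethylene glycol | OCCO | starting material
5 | octal-5(10)-en-8β-ol 3-ethylene ketal, (8S) | O[C@H]1CCC2=C(C1)CCC3(C2)OCCO3 | intermediate
6 | diiodomethane | ICI | starting material
7 | ethylzinc alkoxide of 5 | CC[Zn]O[C@H]1CCC2=C(C1)CCC3(C2)OCCO3 | intermediate
8 | 5β,10β-methanodecalin-8β-ol 3-ethylene ketal (CH2 bridge cis to OH) | O[C@H]1CC[C@@]23C[C@]2(C1)CCC1(C3)OCCO1 | intermediate
9 | 8β-hydroxy-5β,10β-methanodecalin-3-one | O[C@H]1CC[C@@]23C[C@]2(C1)CCC(=O)C3 | intermediate
10 | (4aR,6S)-6-hydroxy-4a-methyl-4,4a,5,6,7,8-hexahydronaphthalen-2(3H)-one | O[C@H]1CCC2=CC(=O)CC[C@]2(C)C1 | intermediate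
11 | 8β-hydroxy-10β-methyl-4-(phenylthiomethyl)octal-4-en-3-one | O[C@H]1CCC2=C(CSc3ccccc3)C(=O)CC[C@]2(C)C1 | intermediate
12 | 8β-hydroxy-4,10β-dimethyloctal-4-en-3-one | O[C@H]1CCC2=C(C)C(=O)CC[C@]2(C)C1 | intermediate
13 | 4,10β-dimethyloctal-4-ene-3β,8β-diol | O[C@H]1CCC2=C(C)[C@@H](O)CC[C@]2(C)C1 | intermediate
14 | 3β-(tert-butyldimethylsilyloxy)-4,10β-dimethyloctal-4-en-8β-ol | O[C@H]1CCC2=C(C)[C@@H](O[Si](C)(C)C(C)(C)C)CC[C@]2(C)C1 | intermediate
15 | 3β-(tert-butyldimethylsilyloxy)-4,10β-dimethyloctal-4-en-8-one | O=C1CCC2=C(C)[C@@H](O[Si](C)(C)C(C)(C)C)CC[C@]2(C)C1 | intermediate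
16 | methyl bromoacetate | COC(=O)CBr | starting material
17 | lithium 7-en-8-olate of 15 | [Li]OC1=CCC2=C(C)[C@@H](O[Si](C)(C)C(C)(C)C)CC[C@]2(C)C1 | intermediate
18 | methyl 3β-(tert-butyldimethylsilyloxy)-8-oxo-13-noreudesm-4-en-12-oate, C7 epimer mixture | COC(=O)CC1CC2=C(C)[C@@H](O[Si](C)(C)C(C)(C)C)CC[C@]2(C)CC1=O | intermediate
19 | methyl 3β-(tert-butyldimethylsilyloxy)-8-oxo-13-noreudesm-4-en-12-oate, 7β side chain | COC(=O)C[C@H]1CC2=C(C)[C@@H](O[Si](C)(C)C(C)(C)C)CC[C@]2(C)CC1=O | intermediate
20 | lithium 8β-alkoxide of the hydroxy ester | COC(=O)C[C@H]1CC2=C(C)[C@@H](O[Si](C)(C)C(C)(C)C)CC[C@]2(C)C[C@H]1O[Li] | intermediate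
21 | 3β-(tert-butyldimethylsilyloxy)-13-noreudesm-4-en-8β,12-olide (7α-H, 8α-H) | O=C1C[C@H]2CC3=C(C)[C@@H](O[Si](C)(C)C(C)(C)C)CC[C@]3(C)C[C@H]2O1 | intermediate
22 | lithium enolate of lactone 21 | [Li]OC1=C[C@H]2CC3=C(C)[C@@H](O[Si](C)(C)C(C)(C)C)CC[C@]3(C)C[C@H]2O1 | intermediate
23 | 13-(dimethylamino)-3β-(tert-butyldimethylsilyloxy)eudesm-4-en-8β,12-olide, C11 epimers | CN(C)CC1[C@H]2CC3=C(C)[C@@H](O[Si](C)(C)C(C)(C)C)CC[C@]3(C)C[C@H]2OC1=O | intermediate
24 | 13-(trimethylammonio) lactone iodide | C[N+](C)(C)CC1[C@H]2CC3=C(C)[C@@H](O[Si](C)(C)C(C)(C)C)CC[C@]3(C)C[C@H]2OC1=O.[I-] | intermediate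
25 | 3β-(tert-butyldimethylsilyloxy)eudesma-4,11(13)-dien-8β,12-olide | C=C1[C@H]2CC3=C(C)[C@@H](O[Si](C)(C)C(C)(C)C)CC[C@]3(C)C[C@H]2OC1=O | intermediate
26 | potassium 8β-hydroxy-3β-(tert-butyldimethylsilyloxy)eudesma-4,11(13)-dien-12-oate | C=C(C(=O)[O-])[C@H]1CC2=C(C)[C@@H](O[Si](C)(C)C(C)(C)C)CC[C@]2(C)C[C@H]1O.[K+] | intermediate
27 | methyl 8β-hydroxy-3β-(tert-butyldimethylsilyloxy)eudesma-4,11(13)-dien-12-oate | C=C(C(=O)OC)[C@H]1CC2=C(C)[C@@H](O[Si](C)(C)C(C)(C)C)CC[C@]2(C)C[C@H]1O | intermediate
28 | methyl 8β-acetoxy-3β-(tert-butyldimethylsilyloxy)eudesma-4,11(13)-dien-12-oate | C=C(C(=O)OC)[C@H]1CC2=C(C)[C@@H](O[Si](C)(C)C(C)(C)C)CC[C@]2(C)C[C@H]1OC(C)=O | intermediate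
29 | methyl 8β-acetoxy-3β-hydroxyeudesma-4,11(13)-dien-12-oate | C=C(C(=O)OC)[C@H]1CC2=C(C)[C@@H](O)CC[C@]2(C)C[C@H]1OC(C)=O | intermediate
30 | (E)-3-methylpent-2-enoic acid | CC/C(C)=C/C(=O)O | starting material
31 | methyl 8β-acetoxy-3β-[(E)-3-methylpent-2-enoyloxy]eudesma-4,11(13)-dien-12-oate (3S,7R,8R,10R) | C=C(C(=O)OC)[C@H]1CC2=C(C)[C@@H](OC(=O)/C=C(\C)CC)CC[C@]2(C)C[C@H]1OC(C)=O | target

## Step count and risks

Total step count: 18. Longest linear sequence: 18 steps, from 1.

**Step 4 (key step).**
- Risk: carbenoid that is unbound, or bound to a dioxolane oxygen, may deliver CH2 to the α face and erode face selectivity. Zinc iodide may also attack the ketal during a slow reaction at the tetrasubstituted alkene.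
- Fallback: drop the ketal and let two hydroxyls direct together. It sets out from 3.
- Oxalic acid in aqueous THF should give (S)-6-hydroxy-3,4,5,6,7,8-hexahydronaphthalen-2(1H)-one F1.
- The ketoreductase of step 1 should reduce the C3 ketone of F1, whose flanks resemble those of 1. This gives the C2-symmetric (2S,6S)-1,2,3,4,5,6,7,8-octahydronaphthalene-2,6-diol F2, with both homoallylic hydroxyls on the β face.
- Et2Zn/CH2I2 should then give 5β,10β-methanodecalin-3β,8β-diol F3 under doubly matched direction, the arrangement best known from the steroid series.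
- The two carbinols of F3 are homotopic, so oxidation with one equivalent of Dess–Martin periodinane (unreacted diol recycled) can give only one hydroxy ketone, 9. The fallback comes back to the route at 9, and the acid of step 5 leads on to 10.

**Step 15 (lactone opening).**
- Risk: hydroxide may add to the exocyclic methylene, and the hydroxy ester may reclose to the lactone during esterification or the following acetylation.
- Fallback: keep the carboxyl oxidation level absent while the C8 hydroxyl is free. It sets out from 25.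
- i-Bu2AlH in CH2Cl2 should reduce the lactone to 3β-(tert-butyldimethylsilyloxy)eudesma-4,11(13)-diene-8β,12-diol F4.
- Ac2O/DMAP/pyridine should give the 8β,12-diacetate F5.
- K2CO3 in MeOH at 0 °C should remove only the unhindered primary allylic acetate, giving 8β-acetoxy-3β-(tert-butyldimethylsilyloxy)eudesma-4,11(13)-dien-12-ol F6.
- MnO2 should give the enal 8β-acetoxy-3β-(tert-butyldimethylsilyloxy)eudesma-4,11(13)-dien-12-al F7.
- Pinnick oxidation (NaClO2, NaH2PO4, 2-methyl-2-butene) should give the acid 8β-acetoxy-3β-(tert-butyldimethylsilyloxy)eudesma-4,11(13)-dien-12-oic acid F8.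
- Trimethylsilyldiazomethane then brings the fallback back to the route at 28.

**Step 11 (C7 alkylation).**
- Risk: proton transfer between enolate and product may cause double alkylation, some deprotonation may occur at C9, and the alkylation may be sluggish.
- Fallback: activate C7 reversibly first. It sets out from 15.
- NaH and diallyl carbonate in refluxing THF should give, under thermodynamic control away from the crowded C9, the β-keto ester allyl 3β-(tert-butyldimethylsilyloxy)-4,10β-dimethyl-8-oxooctal-4-ene-7-carboxylate F9.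
- K2CO3 and 16 in acetone should alkylate the stabilised enolate once, giving the C7-quaternary allyl 7-(2-methoxy-2-oxoethyl) keto diester F10.
- Pd(PPh3)4 and morpholine in THF should remove the allyl ester with decarboxylation to give 18. The NaOMe equilibration of step 11 then brings the fallback back to the route at 19.

Further compounds
F1 | step 4 | (S)-6-hydroxy-3,4,5,6,7,8-hexahydronaphthalen-2(1H)-one | O[C@H]1CCC2=C(C1)CCC(=O)C2
F2 | step 4 | (2S,6S)-1,2,3,4,5,6,7,8-octahydronaphthalene-2,6-diol | O[C@H]1CCC2=C(C1)CC[C@H](O)C2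
F3 | step 4 | 5β,10β-methanodecalin-3β,8β-diol | O[C@H]1CC[C@@]23C[C@]2(C1)CC[C@H](O)C3
F4 | step 15 | 3β-(tert-butyldimethylsilyloxy)eudesma-4,11(13)-diene-8β,12-diol | C=C(CO)[C@H]1CC2=C(C)[C@@H](O[Si](C)(C)C(C)(C)C)CC[C@]2(C)C[C@H]1O
F5 | step 15 | 8β,12-diacetoxy-3β-(tert-butyldimethylsilyloxy)eudesma-4,11(13)-diene | C=C(COC(C)=O)[C@H]1CC2=C(C)[C@@H](O[Si](C)(C)C(C)(C)C)CC[C@]2(C)C[C@H]1OC(C)=O
F6 | step 15 | 8β-acetoxy-3β-(tert-butyldimethylsilyloxy)eudesma-4,11(13)-dien-12-ol | C=C(CO)[C@H]1CC2=C(C)[C@@H](O[Si](C)(C)C(C)(C)C)CC[C@]2(C)C[C@H]1OC(C)=O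
F7 | step 15 | 8β-acetoxy-3β-(tert-butyldimethylsilyloxy)eudesma-4,11(13)-dien-12-al | C=C(C=O)[C@H]1CC2=C(C)[C@@H](O[Si](C)(C)C(C)(C)C)CC[C@]2(C)C[C@H]1OC(C)=O
F8 | step 15 | 8β-acetoxy-3β-(tert-butyldimethylsilyloxy)eudesma-4,11(13)-dien-12-oic acid | C=C(C(=O)O)[C@H]1CC2=C(C)[C@@H](O[Si](C)(C)C(C)(C)C)CC[C@]2(C)C[C@H]1OC(C)=O
F9 | step 11 | allyl 3β-(tert-butyldimethylsilyloxy)-4,10β-dimethyl-8-oxooctal-4-ene-7-carboxylate | C=CCOC(=O)C1CC2=C(C)[C@@H](O[Si](C)(C)C(C)(C)C)CC[C@]2(C)CC1=O
F10 | step 11 | allyl 3β-(tert-butyldimethylsilyloxy)-7-(2-methoxy-2-oxoethyl)-4,10β-dimethyl-8-oxooctal-4-ene-7-carboxylate | C=CCOC(=O)C1(CC(=O)OC)CC2=C(C)[C@@H](O[Si](C)(C)C(C)(C)C)CC[C@]2(C)CC1=O
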